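**Retrosynthetic overview** (C1–C15 = polyketide chain numbering: C1 lactone carbonyl, C9 carbinol, C15 carries the phenyl)
1. Target 12 ⇐ silyl ether 11 by O-desilylation.
2. 11 ⇐ open-chain 8 by a one-operation double aldol as in the polyketide pathway: C12→C7 Knoevenagel closes the cyclohexenone, then C6→C15 vinylogous aldol and dehydration closes the benzene ring.
3. 8 ⇐ triketo ester 5 + triacetic acid lactone 6 (C6–C7 Claisen); the pyrone, the pathway's lactone terminus, is bought.
4. 5 ⇐ half-ester 1 + benzoylacetone 2 (C11–C12 Claisen); the C9 carbinol comes from the desymmetrised 3-silyloxyglutarate 1.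
5. Ring order: pyrone (pre-formed) → alicyclic ring → aromatic ring, the last two in one flask.

Assumption: the (3R)-half-ester 1 (a statin side-chain building block) is bought as the single enantiomer; its acid arm becomes C10–C11 and its ester arm C8–C7, which gives the (S)-carbinol of the target.

**Step 1**
Reactants: 1 (3R)-3-[(tert-butyldimethylsilyl)oxy]-5-methoxy-5-oxopentanoic acid; 2 1-phenylbutane-1,3-dione (benzoylacetone)
Product: 5 methyl (3R)-3-[(tert-butyldimethylsilyl)oxy]-5,7,9-trioxo-9-phenylnonanoate, via acyl imidazolide 3 (not isolated), via dilithio benzoylacetone 4 (not isolated)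
Conditions: 1, CDI (1.05 equiv), THF, 23 °C, 1 h; then cannulate into 2 (3.2 equiv) + LDA (6.4 equiv), THF, −78 → −40 °C; AcOH quench
Reagents that add atoms: none
Why: Hauser–Harris terminal C-acylation (Claisen type) of the 1,3-diketone dianion by the acyl imidazolide, which is far more electrophilic than the methyl ester at −78 °C, so the two glutarate ends stay differentiated and the bought carbinol centre, which is not touched, keeps its configuration.

**Step 2**
Reactants: 5 methyl (3R)-3-[(tert-butyldimethylsilyl)oxy]-5,7,9-trioxo-9-phenylnonanoate; 6 4-hydroxy-6-methyl-2H-pyran-2-one (triacetic acid lactone)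
Product: 8 6-[(4S)-4-[(tert-butyldimethylsilyl)oxy]-2,6,8,10-tetraoxo-10-phenyldecyl]-4-hydroxy-2H-pyran-2-one, via dilithio triacetic acid lactone 7 (not isolated)
Conditions: 6 (4.5 equiv), LDA (9 equiv), THF–DMPU, −78 → −20 °C; add 5, −78 → −10 °C; AcOH quench, pH 5 work-up, crude used at once
Reagents that add atoms: none
Why: Claisen condensation of the 6-methyl carbanion of the pyrone dianion with the β-silyloxy-activated methyl ester (Harris acylation of triacetic acid lactone), while the first equivalents of the dianion convert the triketone into its unreactive polyenolate; no stereocentre is involved.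

**Step 3**
Reactants: 8 6-[(4S)-4-[(tert-butyldimethylsilyl)oxy]-2,6,8,10-tetraoxo-10-phenyldecyl]-4-hydroxy-2H-pyran-2-one
Product: 11 (3S)-3-[(tert-butyldimethylsilyl)oxy]-8-hydroxy-5-(4-hydroxy-2-oxo-2H-pyran-6-yl)-6-phenyl-3,4-dihydronaphthalen-1(2H)-one, via Knoevenagel cyclohexenone 9 (not isolated), via bicyclic aldol 10 (not isolated)
Conditions: 0.1 M potassium phosphate buffer (pH 8.0)–MeCN 1:1, degassed, 23 → 40 °C
Reagents that add atoms: none
Why: Biomimetic polyketide folding in which the most acidic carbon (C12, between two carbonyls) attacks the only non-enolised ketone (C7) in a six-ring intramolecular Knoevenagel condensation and the pyrone-CH2 (C6) of the resulting dienone then closes on the benzoyl carbonyl (C15) in a vinylogous aldol whose dehydration is driven by aromatisation, the near-neutral buffer being too weak for E1cB loss of the β-silyloxy group so that the carbinol centre is carried through unchanged.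

**Step 4**
Reactants: 11 (3S)-3-[(tert-butyldimethylsilyl)oxy]-8-hydroxy-5-(4-hydroxy-2-oxo-2H-pyran-6-yl)-6-phenyl-3,4-dihydronaphthalen-1(2H)-one
Product: 12 Wailupemycin F, (3S)-3,8-dihydroxy-5-(4-hydroxy-2-oxo-2H-pyran-6-yl)-6-phenyl-3,4-dihydronaphthalen-1(2H)-one
Conditions: HF·pyridine, pyridine, THF, 0 → 23 °C
Reagents that add atoms: none
Why: Fluoride-mediated O-desilylation under pyridine-buffered conditions that are too mild to dehydrate the β-hydroxy tetralone to a naphthol; the stereocentre is not involved.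

**Compound list**
1 | (3R)-3-[(tert-butyldimethylsilyl)oxy]-5-methoxy-5-oxopentanoic acid | OC(=O)C[C@@H](O[Si](C)(C)C(C)(C)C)CC(=O)OC | starting material
2 | 1-phenylbutane-1,3-dione (benzoylacetone) | CC(=O)CC(=O)c1ccccc1 | starting material
3 | methyl (3R)-3-[(tert-butyldimethylsilyl)oxy]-5-(1H-imidazol-1-yl)-5-oxopentanoate (acyl imidazolide, formed in situ) | O=C(C[C@@H](O[Si](C)(C)C(C)(C)C)CC(=O)OC)n1ccnc1 | intermediate
4 | dilithium 1-phenylbuta-1,3-diene-1,3-diolate (dianion of 2, formed in situ) | [Li+].[Li+].C=C([O-])C=C([O-])c1ccccc1 | intermediate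
5 | methyl (3R)-3-[(tert-butyldimethylsilyl)oxy]-5,7,9-trioxo-9-phenylnonanoate | O=C(CC(=O)CC(=O)C[C@@H](O[Si](C)(C)C(C)(C)C)CC(=O)OC)c1ccccc1 | intermediate
6 | 4-hydroxy-6-methyl-2H-pyran-2-one (triacetic acid lactone) | Cc1cc(O)cc(=O)o1 | starting material
7 | dilithium salt of 6 deprotonated at the 4-OH and the 6-methyl group (formed in situ) | [Li+].[Li+].[CH2-]c1cc([O-])cc(=O)o1 | intermediate
8 | 6-[(4S)-4-[(tert-butyldimethylsilyl)oxy]-2,6,8,10-tetraoxo-10-phenyldecyl]-4-hydroxy-2H-pyran-2-one | O=C(CC(=O)CC(=O)C[C@@H](O[Si](C)(C)C(C)(C)C)CC(=O)Cc1cc(O)cc(=O)o1)c1ccccc1 | intermediate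
9 | 6-{[(5S)-5-[(tert-butyldimethylsilyl)oxy]-3-oxo-2-(3-oxo-3-phenylpropanoyl)cyclohex-1-en-1-yl]methyl}-4-hydroxy-2H-pyran-2-one (formed in situ) | O=C1C[C@@H](O[Si](C)(C)C(C)(C)C)CC(Cc2cc(O)cc(=O)o2)=C1C(=O)CC(=O)c1ccccc1 | intermediate
10 | (3S)-3-[(tert-butyldimethylsilyl)oxy]-6-hydroxy-5-(4-hydroxy-2-oxo-2H-pyran-6-yl)-6-phenyl-3,4,6,7-tetrahydronaphthalene-1,8(2H,5H)-dione, mixture at C5/C6 (formed in situ) | O=C1C[C@@H](O[Si](C)(C)C(C)(C)C)CC2=C1C(=O)CC(O)(c1ccccc1)C2c1cc(O)cc(=O)o1 | intermediate
11 | (3S)-3-[(tert-butyldimethylsilyl)oxy]-8-hydroxy-5-(4-hydroxy-2-oxo-2H-pyran-6-yl)-6-phenyl-3,4-dihydronaphthalen-1(2H)-one | O=C1C[C@@H](O[Si](C)(C)C(C)(C)C)Cc2c1c(O)cc(-c1ccccc1)c2-c1cc(O)cc(=O)o1 | intermediate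
12 | Wailupemycin F, (3S)-3,8-dihydroxy-5-(4-hydroxy-2-oxo-2H-pyran-6-yl)-6-phenyl-3,4-dihydronaphthalen-1(2H)-one | O=C1C[C@@H](O)Cc2c1c(O)cc(-c1ccccc1)c2-c1cc(O)cc(=O)o1 | target

**Total step count:** 4. **Longest linear sequence:** 4 (1 → 5 → 8 → 11 → 12).

**Steps most likely to fail**

Step 3 (the double aldol). The triketone can instead close in the Harris resorcinol mode (C10→C15), and the β-silyloxy ketone of 9 can lose silanol by E1cB, which aromatises the alicyclic ring and destroys the stereocentre. The fallback sets out from 8 and comes back to the route at 12. The silyl group is taken off first at the open-chain stage with 3HF·NEt3 in MeCN to give the free carbinol 4-hydroxy-6-[(4S)-4-hydroxy-2,6,8,10-tetraoxo-10-phenyldecyl]-2H-pyran-2-one F1. F1 is then folded in the same pH 7–8 buffer without any protecting group. A free hydroxyl is a much poorer leaving group than a silanolate, so the E1cB exit is slowed, and step 4 is no longer needed.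

Step 2 (Claisen of the pyrone dianion with ester 5). The triketone polyenolate can attack its own ester (Dieckmann closure to an achiral 2-acylcyclohexane-1,3-dione), the ester enolate can expel silanolate, and the pyrone dianion is only a moderate nucleophile. The fallback sets out from 1 and 6 and comes back at 8, with the order of the two couplings reversed. The lithium carboxylate of 1 is treated with 7; only the ester end can react and no Dieckmann closure is possible, giving (3S)-3-[(tert-butyldimethylsilyl)oxy]-6-(4-hydroxy-2-oxo-2H-pyran-6-yl)-5-oxohexanoic acid F2. F2 is cyclodehydrated with EDC at high dilution to the enol δ-lactone 6-{(Z)-[(4S)-4-[(tert-butyldimethylsilyl)oxy]-6-oxooxan-2-ylidene]methyl}-4-hydroxy-2H-pyran-2-one F3. This masks the C7 ketone as an enol ester and activates C11 at the same time. The dianion 4 then opens the lactone at its acyl carbon (as in the first stage of a Fujimoto–Belleau reaction), and mild acid quench gives 8.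

Step 1 (acylation of the diketone dianion). The strongly basic dianion can deprotonate the acyl imidazolide α to the carbonyl (ketene formation or loss of silanolate) or attack the methyl ester. The fallback sets out from 1 and 2 and comes back at 5, replacing the dianion by a neutral Mukaiyama-type C-acylation. Acid 1 is converted with Ghosez's reagent into the acid chloride methyl (3S)-5-chloro-3-[(tert-butyldimethylsilyl)oxy]-5-oxopentanoate F4 (same spatial arrangement; the descriptor changes by CIP priority only). Benzoylacetone 2 is converted with TMSOTf/Et3N into (1Z)-1-phenyl-1,3-bis(trimethylsilyloxy)buta-1,3-diene F5. F4 and F5 are combined in CH2Cl2 at −78 → 20 °C with catalytic TMSOTf (Chan-type terminal acylation of a 1,3-bis-silyloxy diene), and aqueous work-up gives 5.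

**Further compounds**
F1 | step 3 | 4-hydroxy-6-[(4S)-4-hydroxy-2,6,8,10-tetraoxo-10-phenyldecyl]-2H-pyran-2-one | O=C(CC(=O)CC(=O)C[C@@H](O)CC(=O)Cc1cc(O)cc(=O)o1)c1ccccc1
F2 | step 2 | (3S)-3-[(tert-butyldimethylsilyl)oxy]-6-(4-hydroxy-2-oxo-2H-pyran-6-yl)-5-oxohexanoic acid | OC(=O)C[C@@H](O[Si](C)(C)C(C)(C)C)CC(=O)Cc1cc(O)cc(=O)o1
F3 | step 2 | 6-{(Z)-[(4S)-4-[(tert-butyldimethylsilyl)oxy]-6-oxooxan-2-ylidene]methyl}-4-hydroxy-2H-pyran-2-one | O=C1C[C@@H](O[Si](C)(C)C(C)(C)C)C/C(=C/c2cc(O)cc(=O)o2)O1
F4 | step 1 | methyl (3S)-5-chloro-3-[(tert-butyldimethylsilyl)oxy]-5-oxopentanoate | O=C(Cl)C[C@@H](O[Si](C)(C)C(C)(C)C)CC(=O)OC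
F5 | step 1 | (1Z)-1-phenyl-1,3-bis(trimethylsilyloxy)buta-1,3-diene | C=C(O[Si](C)(C)C)/C=C(\O[Si](C)(C)C)c1ccccc1
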